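**Plan**

- Retrosynthesis: the nine benzyl ethers and a C3 acetate come off last. The upper pyran ring is then cut in one operation at C2–C3 and C4–C4a, giving an O-aryl oxocarbenium ion (stored as a mixed methyl aryl acetal) and the (E)-enol acetate of catechin-8-ylacetaldehyde.
- Enabling feature: in the upper ring O1–C2–C3–C4–C4a–C8a, the unit C4a=C8a–O1=C2 (B ring on C2) is a cationic 2-oxadiene. C3=C4 is an alkene whose C4 sits on C8 of the lower catechin, so a C4 cation is stabilised by that 2,4,6-trioxygenated A ring.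
- Forward: the acetal comes from 2,3-dihydroxybenzaldehyde and 3,4-bis(benzyloxy)benzaldehyde (steps 1–4). The alkene comes from (+)-catechin (steps 5–11); its formyl carbon becomes C4 and the boron-Wittig carbon becomes C3. The lower chroman is catechin's own, the upper pyran closes in step 12, and steps 13–14 deprotect.
- Stereochemistry: the lower (2R,3S) centres come from (+)-catechin and are never touched. Upper C2, C3 and C4 arise together in step 12: all-trans from the E-alkene and an all-equatorial closure, absolute sense from a chiral acid anion, and any wrong-face adduct is a separable diastereomer.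

Key step: step 12

Assumption: which antipode of the chiral acid is matched with the catechin-derived alkene cannot be foreseen, so step 12 uses the matched antipode, to be found in a first screen of both.

**Route**

Step 1
Reactants: 1 2,3-dihydroxybenzaldehyde
Product: 2 2,3-bis(benzyloxy)benzaldehyde
Conditions: BnBr, K2CO3, DMF, 60 °C
Reagents that add atoms: benzyl bromide, BrCc1ccccc1
Why: Williamson ether synthesis alkylates both phenols under carbonate conditions and leaves the aldehyde alone.

Step 2
Reactants: 2 2,3-bis(benzyloxy)benzaldehyde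
Product: 4 2,3-bis(benzyloxy)phenol, via 2,3-bis(benzyloxy)phenyl formate 3 (not isolated)
Conditions: mCPBA, CH2Cl2, rt; then Et3N (cat.), MeOH, rt
Reagents that add atoms: mCPBA, OOC(=O)c1cccc(Cl)c1
Why: Dakin-type Baeyer–Villiger oxidation, in which the electron-rich aryl group migrates to give formate 3, followed by mild methanolysis that does not touch the benzyl ethers.

Step 3
Reactants: 5 3,4-bis(benzyloxy)benzaldehyde
Product: 6 3,4-bis(benzyloxy)benzaldehyde dimethyl acetal
Conditions: HC(OMe)3, MeOH, p-TsOH (cat.), rt; Et3N quench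
Reagents that add atoms: trimethyl orthoformate, COC(OC)OC; methanol, CO
Why: acid-catalysed acetalisation, driven to completion by the orthoformate as water scavenger.

Step 4
Reactants: 6 3,4-bis(benzyloxy)benzaldehyde dimethyl acetal; 4 2,3-bis(benzyloxy)phenol
Product: 8 3,4-bis(benzyloxy)benzaldehyde 2,3-bis(benzyloxy)phenyl methyl acetal (racemic), via α-chloro ether 7 (not isolated)
Conditions: AcCl, ZnBr2 (cat.), CH2Cl2, 0 °C → rt; then 4, i-Pr2NEt, 0 °C → rt; chromatography on Et3N-deactivated silica
Reagents that add atoms: none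
Why: zinc-catalysed acetal/acid chloride exchange gives chloro ether 7, which O-alkylates the phenol under amine base in the way MOM chloride does (SN1-type Williamson etherification); the acetal centre is racemic and becomes planar in step 12.

Step 5
Reactants: 9 (+)-catechin
Product: 10 5,7,3',4'-tetra-O-benzylcatechin
Conditions: BnBr, K2CO3, DMF, 0 °C → rt
Reagents that add atoms: benzyl bromide, BrCc1ccccc1
Why: Williamson etherification of the four phenols only, since carbonate does not deprotonate the C3 alcohol and is too mild to epimerise C2.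

Step 6
Reactants: 10 5,7,3',4'-tetra-O-benzylcatechin
Product: 11 8-bromo-5,7,3',4'-tetra-O-benzylcatechin
Conditions: NBS (1.0 equiv), CH2Cl2, −78 °C → rt
Reagents that add atoms: N-bromosuccinimide, O=C1CCC(=O)N1Br
Why: electrophilic aromatic bromination, for which C8 is the most reactive position of a 5,7-dialkoxyflavan, so one equivalent at low temperature should give the 8-bromide.

Step 7
Reactants: 11 8-bromo-5,7,3',4'-tetra-O-benzylcatechin
Product: 12 8-bromo-3,5,7,3',4'-penta-O-benzylcatechin
Conditions: NaH, BnBr, TBAI (cat.), DMF, 0 °C → rt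
Reagents that add atoms: benzyl bromide, BrCc1ccccc1
Why: Williamson etherification of the secondary C3 alcohol, which removes the last acidic proton before the organolithium step and touches no stereocentre.

Step 8
Reactants: 12 8-bromo-3,5,7,3',4'-penta-O-benzylcatechin
Product: 15 8-formyl-3,5,7,3',4'-penta-O-benzylcatechin, via aryllithium 13 (not isolated), via lithium hemiaminal alkoxide 14 (not isolated)
Conditions: n-BuLi, THF, −78 °C; DMF, −78 → 0 °C; H2O
Reagents that add atoms: N,N-dimethylformamide, CN(C)C=O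
Why: bromine–lithium exchange outruns benzylic deprotonation at −78 °C, and the doubly ortho-alkoxy-stabilised aryllithium is formylated by DMF (Bouveault formylation).

Step 9
Reactants: 15 8-formyl-3,5,7,3',4'-penta-O-benzylcatechin
Product: 17 (E)-2-(penta-O-benzylcatechin-8-yl)vinylboronic acid pinacol ester, via lithium β,β-diboryl alkoxide 16 (not isolated)
Conditions: CH2(Bpin)2, LiTMP, THF, 0 °C; then 15, −78 °C → rt; H2O
Reagents that add atoms: bis[(pinacolato)boryl]methane, CC1(C)OB(CB2OC(C)(C)C(C)(C)O2)OC1(C)C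
Why: boron–Wittig olefination, in which lithiated bis(boryl)methane adds to the aldehyde and adduct 16 loses the boron–oxygen pair by syn elimination to give the trans-alkenylboronate, so the E geometry is set here.

Step 10
Reactants: 17 (E)-2-(penta-O-benzylcatechin-8-yl)vinylboronic acid pinacol ester
Product: 18 potassium (E)-[2-(penta-O-benzylcatechin-8-yl)vinyl]trifluoroborate
Conditions: aq. KHF2, MeOH/THF, rt; crystallisation
Reagents that add atoms: potassium hydrogen difluoride, [K+].[F-].F
Why: ligand exchange of a pinacol boronate with KHF2 gives the trifluoroborate with retention of alkene geometry, and crystallisation should remove any Z isomer.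

Step 11
Reactants: 18 potassium (E)-[2-(penta-O-benzylcatechin-8-yl)vinyl]trifluoroborate
Product: 19 (E)-2-(3,5,7,3',4'-penta-O-benzylcatechin-8-yl)vinyl acetate
Conditions: AcOH, CuBr (cat.), DMAP, 4 Å MS, O2 (1 atm), MeCN, 40 °C
Reagents that add atoms: acetic acid, CC(=O)O
Why: Chan–Lam-type copper-catalysed oxidative C–O coupling of an alkenyltrifluoroborate with a carboxylic acid, a known route to enol esters that proceeds with retention of alkene geometry.

Step 12
Reactants: 8 3,4-bis(benzyloxy)benzaldehyde 2,3-bis(benzyloxy)phenyl methyl acetal (racemic); 19 (E)-2-(3,5,7,3',4'-penta-O-benzylcatechin-8-yl)vinyl acetate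
Product: 22 (2R,3S,4S)-3-acetoxy-7,8-bis(benzyloxy)-2-[3,4-bis(benzyloxy)phenyl]-4-[(2R,3S)-penta-O-benzylcatechin-8-yl]chroman, via aryl oxocarbenium ion 20 (not isolated), via open-chain C4 cation 21 (not isolated)
Conditions: 3,3'-bis(2,4,6-triisopropylphenyl)-BINOL N-triflylphosphoramide (10 mol %, the antipode that gives the drawn configuration of 22), 5 Å MS, toluene, −40 → −10 °C, slow addition of 8
Reagents that add atoms: none
Why: Proposed new method: the chiral acid protonates the more basic methoxy oxygen of 8 and expels methanol (taken up by the sieves) to give aryl oxocarbenium 20, a cationic 2-oxadiene, as an ion pair with the chiral anion; the acetoxy-bearing carbon of 19 adds to its carbon because the charge then builds on the neighbouring carbon, where the 2,4,6-trioxygenated catechin A ring stabilises it far better than an acyloxy group could stabilise the regioisomeric cation, and cation 21 is captured by the ring carbon ortho to O1 and para to the C7 benzyloxy group, the proton lost returning the catalyst. The closest known reaction types are the Lewis-acid oxa-Povarov reaction of aryl oxocarbenium ions with styrenes and the Povarov reaction of (E)-anethole-type styrenes, neither of which has been run with an enol ester as the 2π partner or under chiral-anion control. The pyran ring closes in a six-membered Friedel–Crafts alkylation (6-exo-trig when the C4 cation is counted in its quinone-methide form), the second bond of a stepwise or strongly asynchronous formal [4+2]. C2 and C3 are set in the first bond formation, the trans relation coming from the approach that keeps the B-ring aryl and the acetoxy group apart, and C4 is set in the chair-like closure that places the catechinyl group equatorial, trans to the acetate and cis to the C2 aryl, which is also what the E-alkene delivers in the concerted limit. The absolute sense (2R,3S,4S) is to come from the chiral anion shielding one face of 20 in the matched pairing with the catechin stereocentres, and since 19 is a single enantiomer any wrong-face adduct is a diastereomer that chromatography removes. The step needs regioselectivity (secured by the trioxygenated ring at C4), chemoselectivity against Friedel–Crafts attack at the free C6 of the catechin ring (secured by its two flanking benzyloxy groups and by slow addition of 8) and facial selectivity (secured by the catalyst).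

Step 13
Reactants: 22 (2R,3S,4S)-3-acetoxy-7,8-bis(benzyloxy)-2-[3,4-bis(benzyloxy)phenyl]-4-[(2R,3S)-penta-O-benzylcatechin-8-yl]chroman
Product: 23 (2R,3S,4S)-7,8-bis(benzyloxy)-2-[3,4-bis(benzyloxy)phenyl]-4-[(2R,3S)-penta-O-benzylcatechin-8-yl]chroman-3-ol
Conditions: NaOMe (cat.), MeOH/THF, rt → 40 °C
Reagents that add atoms: none
Why: Zemplén transesterification removes the only ester, while the benzyl ethers and all five stereocentres are inert to methoxide because no free phenol is present.

Step 14
Reactants: 23 (2R,3S,4S)-7,8-bis(benzyloxy)-2-[3,4-bis(benzyloxy)phenyl]-4-[(2R,3S)-penta-O-benzylcatechin-8-yl]chroman-3-ol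
Product: 24 (2R,3S,4S)-2-(3,4-dihydroxyphenyl)-4-[(2R,3S)-catechin-8-yl]chroman-3,7,8-triol (CNP0231186.1)
Conditions: H2 (1 atm), Pd(OH)2/C, THF/MeOH/H2O, rt; filtration under argon, lyophilisation
Reagents that add atoms: none
Why: hydrogenolysis of the nine benzyl ethers over Pearlman's catalyst, under neutral conditions in which the C2–O1 and C4–aryl benzylic bonds of flavans are expected to persist, so no stereocentre is affected.

**Compound list**

1 | 2,3-dihydroxybenzaldehyde | O=Cc1cccc(O)c1O | starting material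
2 | 2,3-bis(benzyloxy)benzaldehyde | O=Cc1cccc(OCc2ccccc2)c1OCc1ccccc1 | intermediate
3 | 2,3-bis(benzyloxy)phenyl formate (not isolated) | O=COc1cccc(OCc2ccccc2)c1OCc1ccccc1 | intermediate
4 | 2,3-bis(benzyloxy)phenol | Oc1cccc(OCc2ccccc2)c1OCc1ccccc1 | intermediate
5 | 3,4-bis(benzyloxy)benzaldehyde | O=Cc1ccc(OCc2ccccc2)c(OCc2ccccc2)c1 | starting material
6 | 3,4-bis(benzyloxy)benzaldehyde dimethyl acetal | COC(OC)c1ccc(OCc2ccccc2)c(OCc2ccccc2)c1 | intermediate
7 | 1,2-bis(benzyloxy)-4-[chloro(methoxy)methyl]benzene, racemic α-chloro ether (not isolated) | COC(Cl)c1ccc(OCc2ccccc2)c(OCc2ccccc2)c1 | intermediate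
8 | 3,4-bis(benzyloxy)benzaldehyde 2,3-bis(benzyloxy)phenyl methyl acetal, racemic | COC(Oc1cccc(OCc2ccccc2)c1OCc1ccccc1)c1ccc(OCc2ccccc2)c(OCc2ccccc2)c1 | intermediate
9 | (+)-catechin, (2R,3S) | Oc1cc(O)c2c(c1)O[C@H](c1ccc(O)c(O)c1)[C@@H](O)C2 | starting material
10 | (2R,3S)-5,7,3',4'-tetra-O-benzylcatechin | c1c(OCc3ccccc3)cc(OCc3ccccc3)c2c1O[C@H](c1ccc(OCc3ccccc3)c(OCc3ccccc3)c1)[C@@H](O)C2 | intermediate
11 | (2R,3S)-8-bromo-5,7,3',4'-tetra-O-benzylcatechin | Brc1c(OCc3ccccc3)cc(OCc3ccccc3)c2c1O[C@H](c1ccc(OCc3ccccc3)c(OCc3ccccc3)c1)[C@@H](O)C2 | intermediate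
12 | (2R,3S)-8-bromo-3,5,7,3',4'-penta-O-benzylcatechin | Brc1c(OCc3ccccc3)cc(OCc3ccccc3)c2c1O[C@H](c1ccc(OCc3ccccc3)c(OCc3ccccc3)c1)[C@@H](OCc1ccccc1)C2 | intermediate
13 | (2R,3S)-8-lithio-3,5,7,3',4'-penta-O-benzylcatechin (not isolated) | [Li]c1c(OCc3ccccc3)cc(OCc3ccccc3)c2c1O[C@H](c1ccc(OCc3ccccc3)c(OCc3ccccc3)c1)[C@@H](OCc1ccccc1)C2 | intermediate
14 | lithium (dimethylamino)[(2R,3S)-penta-O-benzylcatechin-8-yl]methoxide, epimers at the new carbon (not isolated) | [Li+].[O-]C(N(C)C)c1c(OCc3ccccc3)cc(OCc3ccccc3)c2c1O[C@H](c1ccc(OCc3ccccc3)c(OCc3ccccc3)c1)[C@@H](OCc1ccccc1)C2 | intermediate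
15 | (2R,3S)-8-formyl-3,5,7,3',4'-penta-O-benzylcatechin | O=Cc1c(OCc3ccccc3)cc(OCc3ccccc3)c2c1O[C@H](c1ccc(OCc3ccccc3)c(OCc3ccccc3)c1)[C@@H](OCc1ccccc1)C2 | intermediate
16 | lithium 2,2-bis(pinacolboryl)-1-[(2R,3S)-penta-O-benzylcatechin-8-yl]ethoxide, epimers at the carbinol carbon (not isolated) | [Li+].[O-]C(C(B3OC(C)(C)C(C)(C)O3)B3OC(C)(C)C(C)(C)O3)c1c(OCc3ccccc3)cc(OCc3ccccc3)c2c1O[C@H](c1ccc(OCc3ccccc3)c(OCc3ccccc3)c1)[C@@H](OCc1ccccc1)C2 | intermediate
17 | (E)-2-[(2R,3S)-penta-O-benzylcatechin-8-yl]vinylboronic acid pinacol ester | CC1(C)OB(/C=C/c2c(OCc4ccccc4)cc(OCc4ccccc4)c3c2O[C@H](c2ccc(OCc4ccccc4)c(OCc4ccccc4)c2)[C@@H](OCc2ccccc2)C3)OC1(C)C | intermediate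
18 | potassium (E)-{2-[(2R,3S)-penta-O-benzylcatechin-8-yl]vinyl}trifluoroborate | [K+].F[B-](F)(F)/C=C/c1c(OCc3ccccc3)cc(OCc3ccccc3)c2c1O[C@H](c1ccc(OCc3ccccc3)c(OCc3ccccc3)c1)[C@@H](OCc1ccccc1)C2 | intermediate
19 | (E)-2-[(2R,3S)-3,5,7,3',4'-penta-O-benzylcatechin-8-yl]vinyl acetate | CC(=O)O/C=C/c1c(OCc3ccccc3)cc(OCc3ccccc3)c2c1O[C@H](c1ccc(OCc3ccccc3)c(OCc3ccccc3)c1)[C@@H](OCc1ccccc1)C2 | intermediate
20 | [3,4-bis(benzyloxy)benzylidene][2,3-bis(benzyloxy)phenyl]oxonium, aryl oxocarbenium ion paired with the chiral phosphoramide anion (not isolated) | c1ccccc1COc1ccc(C=[O+]c2cccc(OCc3ccccc3)c2OCc2ccccc2)cc1OCc1ccccc1 | intermediate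
21 | open-chain C4 carbocation after C2–C3 bond formation, C2 and C3 configured as in 22 (not isolated) | c1ccccc1COc1ccc([C@@H](Oc2cccc(OCc3ccccc3)c2OCc2ccccc2)[C@@H](OC(C)=O)[CH+]c2c(OCc3ccccc3)cc(OCc3ccccc3)c3c2O[C@H](c2ccc(OCc4ccccc4)c(OCc4ccccc4)c2)[C@@H](OCc2ccccc2)C3)cc1OCc1ccccc1 | intermediate
22 | (2R,3S,4S)-3-acetoxy-7,8-bis(benzyloxy)-2-[3,4-bis(benzyloxy)phenyl]-4-[(2R,3S)-penta-O-benzylcatechin-8-yl]chroman (nona-O-benzyl 3-O-acetate) | c1ccccc1COc1ccc([C@H]2Oc3c(ccc(OCc4ccccc4)c3OCc3ccccc3)[C@@H](c3c(OCc4ccccc4)cc(OCc4ccccc4)c4c3O[C@H](c3ccc(OCc5ccccc5)c(OCc5ccccc5)c3)[C@@H](OCc3ccccc3)C4)[C@@H]2OC(C)=O)cc1OCc1ccccc1 | intermediate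
23 | (2R,3S,4S)-7,8-bis(benzyloxy)-2-[3,4-bis(benzyloxy)phenyl]-4-[(2R,3S)-penta-O-benzylcatechin-8-yl]chroman-3-ol (nona-O-benzyl 3-ol) | c1ccccc1COc1ccc([C@H]2Oc3c(ccc(OCc4ccccc4)c3OCc3ccccc3)[C@@H](c3c(OCc4ccccc4)cc(OCc4ccccc4)c4c3O[C@H](c3ccc(OCc5ccccc5)c(OCc5ccccc5)c3)[C@@H](OCc3ccccc3)C4)[C@@H]2O)cc1OCc1ccccc1 | intermediate
24 | (2R,3S,4S)-2-(3,4-dihydroxyphenyl)-4-[(2R,3S)-catechin-8-yl]chroman-3,7,8-triol, CNP0231186.1 | Oc1ccc([C@H]2Oc3c(ccc(O)c3O)[C@@H](c3c(O)cc(O)c4c3O[C@H](c3ccc(O)c(O)c3)[C@@H](O)C4)[C@@H]2O)cc1O | target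

**Count and risks**

Total step count: 14. Longest linear sequence: 10 steps (steps 5–14, from (+)-catechin 9 to 24).

Steps most likely to fail:

1. Step 12 (the proposed method). Four processes may defeat it:
   - ionisation of the acetal in the wrong sense, with loss of the phenol instead of methanol;
   - Friedel–Crafts attack of the oxocarbenium at the free C6 of the catechin ring;
   - acid-induced oligomerisation of the electron-rich enol acetate;
   - poor facial discrimination by the chiral anion.

   Fallback with known chemistry, from aldehyde 15 and phenol 4, returning at 23: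
   - Claisen–Schmidt condensation of 15 with commercial 3',4'-bis(benzyloxy)acetophenone (KOH, EtOH/THF) should give the (E)-enone F1.
   - Heating F1 with phenol 4 and an acid (p-TsOH, toluene) should give the 2,4-diaryl-4H-chromene as its (4S) epimer F2 together with the (4R) epimer F3. This is a conjugate Friedel–Crafts addition of the phenol carbon ortho to the hydroxyl, followed by cyclodehydration; the two epimers are diastereomers and are to be separated by chromatography.
   - Hydroboration–oxidation of F2 (BH3·SMe2, THF; then NaOH, H2O2) places boron on C3 and adds H and B syn on the face opposite the C4 substituent. This is the known route from flav-2-enes to 2,3-trans-flavan-3-ols and should give 23 with the 2,3-trans-3,4-trans arrangement.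
   - Here C4–C4a is made by intermolecular arylation and O1–C2 by condensation, and the acetate stage 22 is bypassed.

2. Step 11. The electron-rich alkenyl borate may undergo protodeboronation under the acidic, oxidising conditions, or the alkene geometry may erode during copper transmetalation.

   Fallback from boronate 17, returning at 19:
   - Oxidation of 17 with NaBO3·4H2O (THF/H2O) should give 2-(penta-O-benzylcatechin-8-yl)acetaldehyde F4.
   - Enol acetylation of F4 (Ac2O, KOAc, 100 °C) is expected to favour the E isomer because the di-ortho-substituted aryl group disfavours the Z form.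
   - 19 is separated by chromatography from the (Z)-enol acetate F5, which can be re-equilibrated with catalytic iodine.
   - Geometry then rests on thermodynamic preference and separation rather than on a stereospecific coupling.

3. Step 4. The highly stabilised benzylic cation from 7 may alkylate the electron-rich phenol ring on carbon instead of on oxygen, and the mixed acetal may hydrolyse during isolation.

   Fallback from aldehyde 5 and phenol 4, returning at 8:
   - NaBH4 reduction of 5 gives 3,4-bis(benzyloxy)benzyl alcohol F6.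
   - Mitsunobu etherification of F6 with 4 (PPh3, DIAD, THF) gives 3,4-bis(benzyloxy)benzyl 2,3-bis(benzyloxy)phenyl ether F7.
   - DDQ in CH2Cl2 containing dry methanol and 4 Å MS abstracts hydride from the dialkoxybenzylic methylene, and methanol traps the resulting cation to give 8.
   - The O-aryl bond is thus made on a plain benzyl ether and the acetal oxidation level is reached afterwards.

**Further compounds**

F1 | step 12 | (E)-1-[3,4-bis(benzyloxy)phenyl]-3-[(2R,3S)-penta-O-benzylcatechin-8-yl]prop-2-en-1-one | O=C(/C=C/c1c(OCc3ccccc3)cc(OCc3ccccc3)c2c1O[C@H](c1ccc(OCc3ccccc3)c(OCc3ccccc3)c1)[C@@H](OCc1ccccc1)C2)c1ccc(OCc2ccccc2)c(OCc2ccccc2)c1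
F2 | step 12 | (4S)-7,8-bis(benzyloxy)-2-[3,4-bis(benzyloxy)phenyl]-4-[(2R,3S)-penta-O-benzylcatechin-8-yl]-4H-chromene | c1ccccc1COc1ccc(C2=C[C@H](c3c(OCc4ccccc4)cc(OCc4ccccc4)c4c3O[C@H](c3ccc(OCc5ccccc5)c(OCc5ccccc5)c3)[C@@H](OCc3ccccc3)C4)c3ccc(OCc4ccccc4)c(OCc4ccccc4)c3O2)cc1OCc1ccccc1
F3 | step 12 | (4R)-7,8-bis(benzyloxy)-2-[3,4-bis(benzyloxy)phenyl]-4-[(2R,3S)-penta-O-benzylcatechin-8-yl]-4H-chromene | c1ccccc1COc1ccc(C2=C[C@@H](c3c(OCc4ccccc4)cc(OCc4ccccc4)c4c3O[C@H](c3ccc(OCc5ccccc5)c(OCc5ccccc5)c3)[C@@H](OCc3ccccc3)C4)c3ccc(OCc4ccccc4)c(OCc4ccccc4)c3O2)cc1OCc1ccccc1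
F4 | step 11 | 2-[(2R,3S)-penta-O-benzylcatechin-8-yl]acetaldehyde | O=CCc1c(OCc3ccccc3)cc(OCc3ccccc3)c2c1O[C@H](c1ccc(OCc3ccccc3)c(OCc3ccccc3)c1)[C@@H](OCc1ccccc1)C2
F5 | step 11 | (Z)-2-[(2R,3S)-penta-O-benzylcatechin-8-yl]vinyl acetate | CC(=O)O/C=C\c1c(OCc3ccccc3)cc(OCc3ccccc3)c2c1O[C@H](c1ccc(OCc3ccccc3)c(OCc3ccccc3)c1)[C@@H](OCc1ccccc1)C2
F6 | step 4 | 3,4-bis(benzyloxy)benzyl alcohol | OCc1ccc(OCc2ccccc2)c(OCc2ccccc2)c1
F7 | step 4 | 3,4-bis(benzyloxy)benzyl 2,3-bis(benzyloxy)phenyl ether | c1ccccc1COc1ccc(COc2cccc(OCc3ccccc3)c2OCc2ccccc2)cc1OCc1ccccc1
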